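**Plan**

1. Locants: 8-azabicyclo[4.3.1]decane core with C1 = quaternary bridgehead, C2=C3–C4–C5 = four-carbon bridge of the seven-membered ring B, C6 = CH bridgehead, C7–N8–C9 = piperidine bridge (ring E), C10 = spiro one-carbon bridge; ring A = lactol, ring C = cyclopentene ester on C1–C2, ring D = cyclopentene on C2=C3.
2. Cuts, in order: C7H2 back to a lactam; the ring A C–O bond, the C10–CH2CH2 bond (Michael) and the C10–CH2O carbon (Wittig) back to a C10 ketone; the ring D bond C3–CH2 (4π electrocyclization) and the ring C bond CH(CO2Me)–C (aldol) back to a C2 enol triflate; then C6–C10 together with the C5–C6 shift back to a diazoacetamide on a cyclohexane-1,3-dione.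
3. Enabling feature: C1 carries C10 and C2, two ring B carbons that can both be carbonyl carbons, so C1 is C2 of a prochiral 2,2-disubstituted cyclohexane-1,3-dione, and C9–N8–C7 plus C6 is an N-methyl diazoacetamide. Insertion of the diazo carbon C6 between C10 and C5 closes ring E and enlarges the six-membered dione ring to ring B in one event.
4. Forward order: dione ring, then rings E and B together (ring expansion), ring C (aldol), ring D (electrocyclization), the C10 quaternary centre, ring A (lactol), last the amine.
5. Stereochemistry: C1 from a catalyst-controlled choice between enantiotopic carbonyls, C6 forced by the bridge, C10 from Michael addition on the ring E face, the hemiketal carbon from anomeric equilibration.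

Key step: step 4

Assumption: the hemiketal carbon of the target is the thermodynamically preferred anomer (axial OH, equatorial ethyl on the tetrahydropyran chair that places C1 equatorial), so it is left to equilibration.

**Route**

Step 1
Reactants: 1 cyclohexane-1,3-dione; 2 methyl acrylate
Product: 3 methyl 3-(2,6-dioxocyclohexyl)propanoate
Conditions: NaOMe (0.1 equiv), MeOH, 65 °C
Reagents that add atoms: none
Why: Base-catalysed Michael addition of the dione enolate (through C2) to the acrylate; no stereocentre is formed.

Step 2
Reactants: 3 methyl 3-(2,6-dioxocyclohexyl)propanoate; 4 2-bromo-N-methylacetamide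
Product: 6 methyl 3-[1-({(bromoacetyl)(methyl)amino}methyl)-2,6-dioxocyclohexyl]propanoate, via N-hydroxymethyl amide 5 (not isolated)
Conditions: (CH2O)n, CF3CO2H/CH2Cl2 (1:4), rt
Reagents that add atoms: formaldehyde (as paraformaldehyde), C=O
Why: Tscherniac–Einhorn amidoalkylation: in acid, 4 and formaldehyde give 5 and from it the N-acyliminium ion, which the enol of 3 captures at C2 (O-alkylation is reversible), so that the quaternary carbon of an achiral, prochiral 2,2-disubstituted dione is formed.

Step 3
Reactants: 6 bromoacetamide dione
Product: 8 methyl 3-[1-({(diazoacetyl)(methyl)amino}methyl)-2,6-dioxocyclohexyl]propanoate, via alkylated ditosylhydrazide 7 (not isolated)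
Conditions: TsNHNHTs, DBU, THF, 0 °C
Reagents that add atoms: N,N'-ditosylhydrazine, Cc1ccc(cc1)S(=O)(=O)NNS(=O)(=O)c1ccc(C)cc1
Why: Diazo synthesis from an α-bromoacetyl group: SN2 displacement of bromide by the ditosylhydrazide anion gives 7, and two base-induced eliminations of sulfinate give the diazoacetamide under non-nucleophilic conditions that spare the cleavage-prone non-enolisable β-diketone; no stereocentre is formed.

Step 4
Reactants: 8 diazoacetamide dione
Product: 10 methyl 3-[(1R,6S)-8-methyl-2,7,10-trioxo-8-azabicyclo[4.3.1]decan-1-yl]propanoate, via diazonium betaine 9 (not isolated)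
Conditions: Sc(OTf)3 (10 mol %), chiral N,N'-dioxide ligand from pipecolic acid and 2,6-diisopropylaniline (12 mol %), 4 Å MS, CH2Cl2, −20 to 0 °C
Reagents that add atoms: none
Why: Proposed new method: the scandium-bound β-diketone is attacked at one of its two enantiotopic carbonyl carbons by the nucleophilic diazo carbon, which closes ring E in the 6-exo-trig mode and gives the diazonium betaine 9; the ring CH2 group (C5) antiperiplanar to the C–N2 bond then shifts from the alkoxide carbon (C10) to the diazonium carbon (C6) with loss of N2, so that the cyclohexanone becomes the cycloheptanone ring B and the alkoxide becomes the C10 bridge ketone. The closest known reaction types are the Lewis-acid-promoted Büchner–Curtius–Schlotterbeck (Tiffeneau–Demjanov-type) ring enlargement of cyclic ketones by α-diazo carbonyl compounds, its enantioselective variants under chiral scandium N,N'-dioxide catalysis, and the intramolecular diazoalkane–ketone ring enlargement that leads to bridged bicyclic ketones; the tethered diazoacetamide and the desymmetrisation of a 1,3-diketone are new. C1 is set by the catalyst, which decides which carbonyl group is attacked (the ligand antipode is chosen so that the (1R,6S) product results), and C6 follows without choice because the three-atom bridge can span C1 and C6 on one face only. The step needs group selectivity between the carbonyls and migration of C5 in place of migration of C1 or epoxide closure; C1 is quaternary and bears the second acyl group, which makes it a poor migrating group, while C5 is an unhindered CH2 group that can stand anti to an axial diazonium group on the chair-like betaine ring. C6 is a bridgehead and C1 is quaternary, so product 10 is configurationally stable.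

Step 5
Reactants: 10 bicyclic keto lactam
Product: 12 methyl 3-[(1R,6S)-8-methyl-7,10-dioxo-2-(trifluoromethanesulfonyloxy)-8-azabicyclo[4.3.1]dec-2-en-1-yl]propanoate, via potassium enolate 11 (not isolated)
Conditions: KN(SiMe3)2, THF, −78 °C; PhNTf2
Reagents that add atoms: N-phenylbis(trifluoromethanesulfonimide), O=S(=O)(N(c1ccccc1)S(=O)(=O)C(F)(F)F)C(F)(F)F
Why: Kinetic enolisation and O-triflation: only C3 offers an α-hydrogen to a ketone (C10 is flanked by the quaternary C1 and the bridgehead C6), so a single enol triflate results and no stereocentre is touched.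

Step 6
Reactants: 12 enol triflate; 13 tributyl(vinyl)stannane
Product: 14 methyl 3-[(1S,6S)-8-methyl-7,10-dioxo-2-(prop-2-enoyl)-8-azabicyclo[4.3.1]dec-2-en-1-yl]propanoate
Conditions: Pd(PPh3)4 (5 mol %), LiCl, CO (1 atm), THF, 55 °C
Reagents that add atoms: carbon monoxide, [C-]#[O+]
Why: Carbonylative Stille coupling (oxidative addition of zerovalent palladium to the enol triflate, CO insertion, transmetalation from tin, reductive elimination) gives the cross-conjugated divinyl ketone; no stereocentre is formed (the C1 descriptor changes through the priority rules only).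

Step 7
Reactants: 14 divinyl ketone
Product: 15 ring C aldol adduct (tertiary bis-allylic alcohol, mixture at the two new centres)
Conditions: LiN(SiMe3)2, THF, −78 °C; AcOH
Reagents that add atoms: none
Why: Intramolecular aldol addition: the dienone and the C10 ketone have no α-hydrogen, so the ester is enolised and its enolate closes ring C by 5-exo-trig attack on the dienone carbonyl (attack on C3 would be 5-endo and attack on C10 would give a four-membered ring); the two new stereocentres are removed in step 8 and need no control.

Step 8
Reactants: 15 ring C aldol adduct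
Product: 17 tetracyclic dienoate ketone, via ring D cyclopentadiene isomer 16 (not isolated)
Conditions: TsOH·H2O (0.3 equiv), ClCH2CH2Cl, rt to 50 °C
Reagents that add atoms: none
Why: Acid ionises the tertiary bis-allylic alcohol to a pentadienyl cation that ring C holds in the U shape, conrotatory 4π electrocyclization (Nazarov-type, the reaction by which divinyl carbinols are turned into cyclopentadienes) closes ring D between C3 and the vinyl terminus, and proton loss followed by acid-mediated double-bond migration via 16 ends at the fully conjugated dienoate, in which both stereocentres of step 7 are gone.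

Step 9
Reactants: 17 tetracyclic dienoate ketone
Product: 18 C10 methoxymethylene enol ether (E/Z mixture)
Conditions: Ph3P(CH2OMe)Cl, KOtBu, THF, 0 °C to rt
Reagents that add atoms: (methoxymethyl)triphenylphosphonium chloride, COC[P+](c1ccccc1)(c1ccccc1)c1ccccc1.[Cl-]
Why: Wittig methoxymethylenation of the only ketone left, the strained non-enolisable C10 bridge ketone; the ester and the lactam do not react with the ylide and the enol ether geometry is of no consequence.

Step 10
Reactants: 18 enol ether
Product: 19 C10 aldehyde (mixture of C10 epimers)
Conditions: 2 M HCl, THF, rt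
Reagents that add atoms: water, O
Why: Acid-catalysed enol ether hydrolysis (protonation at C10, hemiacetal, loss of methanol) gives the aldehyde as a mixture of C10 epimers, which is harmless because C10 is planarised again in step 11.

Step 11
Reactants: 19 C10 aldehyde; 20 ethyl vinyl ketone
Product: 21 keto aldehyde with quaternary C10
Conditions: DBU (0.1 equiv), MeCN, −20 to 0 °C
Reagents that add atoms: none
Why: Base-catalysed Michael addition of the aldehyde enolate to the enone creates the quaternary carbon C10; the electrophile should enter from the ring E face, where C10 is flanked by the flat amide carbon C7 and one CH2 group (C9), and not from the ring B face, where C2 carries the fused rings C and D, so that the 3-oxopentyl chain comes to lie over ring E and the formyl group over ring B as the target requires.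

Step 12
Reactants: 21 keto aldehyde
Product: 23 lactol lactam (7-oxo derivative of the target), via hydroxy ketone 22 (not isolated)
Conditions: NaBH(OAc)3, AcOH (cat.), ClCH2CH2Cl, rt
Reagents that add atoms: none
Why: Triacetoxyborohydride reduction is selective for the aldehyde over the ketone, ester and lactam, and the alcohol 22 then adds to the ketone (6-exo-trig) to close ring A, the hemiketal carbon equilibrating to the anomer with axial hydroxyl (anomeric effect) and equatorial ethyl group.

Step 13
Reactants: 23 lactol lactam
Product: 24 target CNP0192143.3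
Conditions: Zn(OAc)2 (10 mol %), (EtO)3SiH, THF, 40 °C; aq. NaHCO3
Reagents that add atoms: none
Why: Zinc-catalysed hydrosilylation reduces the tertiary lactam to the tertiary amine and tolerates the ester, the dienoate and the ketone masked as hemiketal; no stereocentre is touched and the product is the target.

**Compound list**

1 | cyclohexane-1,3-dione | O=C1CCCC(=O)C1 | starting material
2 | methyl acrylate | C=CC(=O)OC | starting material
3 | methyl 3-(2,6-dioxocyclohexyl)propanoate | COC(=O)CCC1C(=O)CCCC1=O | intermediate
4 | 2-bromo-N-methylacetamide | CNC(=O)CBr | starting material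
5 | 2-bromo-N-(hydroxymethyl)-N-methylacetamide | OCN(C)C(=O)CBr | intermediate
6 | methyl 3-[1-({(bromoacetyl)(methyl)amino}methyl)-2,6-dioxocyclohexyl]propanoate (achiral) | COC(=O)CCC1(CN(C)C(=O)CBr)C(=O)CCCC1=O | intermediate
7 | alkylated ditosylhydrazide (bromide of 6 replaced by N(Ts)NHTs) | COC(=O)CCC1(CN(C)C(=O)CN(NS(=O)(=O)c2ccc(C)cc2)S(=O)(=O)c2ccc(C)cc2)C(=O)CCCC1=O | intermediate
8 | methyl 3-[1-({(diazoacetyl)(methyl)amino}methyl)-2,6-dioxocyclohexyl]propanoate (achiral, prochiral) | COC(=O)CCC1(CN(C)C(=O)C=[N+]=[N-])C(=O)CCCC1=O | intermediate
9 | diazonium betaine (alkoxide on the attacked carbonyl carbon, diazonium on the new ring E carbon; quaternary carbon as in 10) | [O-]C23CCCC(=O)[C@@]2(CCC(=O)OC)CN(C)C(=O)C3[N+]#N | intermediate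
10 | methyl 3-[(1R,6S)-8-methyl-2,7,10-trioxo-8-azabicyclo[4.3.1]decan-1-yl]propanoate | O=C2[C@@H]1CCCC(=O)[C@@]2(CCC(=O)OC)CN(C)C1=O | intermediate
11 | potassium C2 enolate of 10 (C2=C3) | O=C2[C@@H]1CCC=C([O-])[C@@]2(CCC(=O)OC)CN(C)C1=O.[K+] | intermediate
12 | methyl 3-[(1R,6S)-8-methyl-7,10-dioxo-2-(trifluoromethanesulfonyloxy)-8-azabicyclo[4.3.1]dec-2-en-1-yl]propanoate | O=C2[C@@H]1CCC=C(OS(=O)(=O)C(F)(F)F)[C@@]2(CCC(=O)OC)CN(C)C1=O | intermediate
13 | tributyl(vinyl)stannane | C=C[Sn](CCCC)(CCCC)CCCC | starting material
14 | methyl 3-[(1S,6S)-8-methyl-7,10-dioxo-2-(prop-2-enoyl)-8-azabicyclo[4.3.1]dec-2-en-1-yl]propanoate | O=C2[C@@H]1CCC=C(C(=O)C=C)[C@@]2(CCC(=O)OC)CN(C)C1=O | intermediate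
15 | ring C aldol adduct: cyclopentane ring C on C1–C2 carrying OH and vinyl on the carbon bound to C2 and CO2Me on the next carbon, C2=C3 alkene, bridgeheads as in 10, mixture at the two new centres | O=C2[C@@H]1CCC=C4C(O)(C=C)C(C(=O)OC)C[C@@]42CN(C)C1=O | intermediate
16 | ring D cyclopentadiene isomer (C2=C3 and a second ring D double bond, ester carbon sp3, bridgeheads as in 10) | O=C2[C@@H]1CCC3=C4C(=CC3)C(C(=O)OC)C[C@@]42CN(C)C1=O | intermediate
17 | tetracyclic dienoate ketone (rings B, C, D, E; C10 ketone, C7 lactam; bridgeheads as in the target) | O=C2[C@@H]1CCC3=C4C(=C(C(=O)OC)C[C@@]42CN(C)C1=O)CC3 | intermediate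
18 | C10 methoxymethylene enol ether of 17 (E/Z mixture) | COC=C2[C@@H]1CCC3=C4C(=C(C(=O)OC)C[C@@]42CN(C)C1=O)CC3 | intermediate
19 | C10 carbaldehyde (C10–H, both epimers) | O=CC2[C@@H]1CCC3=C4C(=C(C(=O)OC)C[C@@]42CN(C)C1=O)CC3 | intermediate
20 | ethyl vinyl ketone (pent-1-en-3-one) | CCC(=O)C=C | starting material
21 | keto aldehyde: C10 bears the 3-oxopentyl chain on the ring E face and CHO on the ring B face | CCC(=O)CC[C@@]2(C=O)[C@@H]1CCC3=C4C(=C(C(=O)OC)C[C@@]42CN(C)C1=O)CC3 | intermediate
22 | hydroxy ketone (CH2OH in place of CHO of 21) | CCC(=O)CC[C@@]2(CO)[C@@H]1CCC3=C4C(=C(C(=O)OC)C[C@@]42CN(C)C1=O)CC3 | intermediate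
23 | lactol lactam (7-oxo derivative of the target; hemiketal with axial OH) | CC[C@]1(O)CC[C@@]2(CO1)[C@@H]1CCC3=C4C(=C(C(=O)OC)C[C@@]42CN(C)C1=O)CC3 | intermediate
24 | target CNP0192143.3 | CC[C@]1(O)CC[C@@]2(CO1)[C@@H]1CCC3=C4C(=C(C(=O)OC)C[C@@]42CN(C)C1)CC3 | target

Total step count: 13
Longest linear sequence: 13 steps (1 to 24)

**Steps most likely to fail**

Step 4. The betaine may collapse by migration of the wrong ring bond or by epoxide closure, or the catalyst may discriminate poorly between the two carbonyl groups. The fallback uses known chemistry, sets out from 8 and returns at 10. A ketoreductase (NADPH recycled with glucose dehydrogenase and glucose, pH 7 buffer, 30 °C), picked from a panel for the required sense, reduces one of the enantiotopic carbonyl groups of 8 to the hydroxy ketone F1; the carbinol configuration is of no consequence. TBSCl and imidazole in DMF give the silyl ether F2. LiN(iPr)2 at −78 °C adds the lithiated diazoacetamide to the one remaining ketone and gives the β-hydroxy-α-diazo lactam F3. Rh2(OAc)4 in CH2Cl2 forms the carbene, to which the ring CH2 group that stands out of the lactam plane shifts (the known ring enlargement of β-hydroxy-α-diazo carbonyl compounds), giving the silyloxy keto lactam F4. HF·pyridine gives the hydroxy keto lactam F5, and Swern oxidation gives 10.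

Step 11. Facial selectivity in the attack on the enolate of 19 may be poor or reversed, since the two faces of C10 differ only moderately. The fallback sets out from 19 and returns at 23; it introduces the two C10 substituents in the opposite order, so that an electrophile entering from the ring B face becomes the one required. Aqueous CH2O with Et3N in THF hydroxymethylates 19 to the hydroxy aldehyde F6 (CH2OH over ring B, CHO over ring E). Wittig reaction with Ph3P=CHC(O)Et in toluene at 90 °C gives the enone F7. Conjugate reduction with [(Ph3P)CuH]6 in benzene, which spares the hindered tetrasubstituted dienoate, gives hydroxy ketone 22, which closes to 23.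

Step 8. The pentadienyl cation may only lose a proton to a cross-conjugated triene, or oligomerise, instead of cyclising. The fallback sets out from 14 and returns at 17; it closes the two rings in the opposite order. Nazarov cyclization of the divinyl ketone 14 (CF3SO3H, CH2Cl2, 0 °C) closes ring D first and gives the cyclopentenone F8. Base-mediated intramolecular aldol condensation (KOtBu, tBuOH/THF) of the ester with the ring D ketone then closes ring C and gives 17 directly.

Further compounds
F1 | step 4 | hydroxy ketone: methyl 3-[1-({(diazoacetyl)(methyl)amino}methyl)-2-hydroxy-6-oxocyclohexyl]propanoate, quaternary carbon as in 10 | O=C2CCCC(O)[C@@]2(CCC(=O)OC)CN(C)C(=O)C=[N+]=[N-]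
F2 | step 4 | tert-butyldimethylsilyl ether of F1 | O=C2CCCC(O[Si](C)(C)C(C)(C)C)[C@@]2(CCC(=O)OC)CN(C)C(=O)C=[N+]=[N-]
F3 | step 4 | β-hydroxy-α-diazo lactam (ring E closed, tertiary alcohol, silyl ether kept) | OC23CCCC(O[Si](C)(C)C(C)(C)C)[C@@]2(CCC(=O)OC)CN(C)C(=O)C3=[N+]=[N-]
F4 | step 4 | silyloxy keto lactam (10 with OTBS at C2) | O=C2[C@@H]1CCCC(O[Si](C)(C)C(C)(C)C)[C@@]2(CCC(=O)OC)CN(C)C1=O
F5 | step 4 | hydroxy keto lactam (10 with OH at C2) | O=C2[C@@H]1CCCC(O)[C@@]2(CCC(=O)OC)CN(C)C1=O
F6 | step 11 | hydroxy aldehyde: C10 bears CH2OH on the ring B face and CHO on the ring E face | O=C[C@@]2(CO)[C@@H]1CCC3=C4C(=C(C(=O)OC)C[C@@]42CN(C)C1=O)CC3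
F7 | step 11 | (E)-enone: C10 bears CH2OH and (E)-3-oxopent-1-enyl | CCC(=O)/C=C/[C@@]2(CO)[C@@H]1CCC3=C4C(=C(C(=O)OC)C[C@@]42CN(C)C1=O)CC3
F8 | step 8 | ring D cyclopentenone (C2=C3 enone, ring C still open, ester chain on C1) | O=C2[C@@H]1CCC3=C(C(=O)CC3)[C@@]2(CCC(=O)OC)CN(C)C1=O
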